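**Strategy.** Ring B of this ent-labdane is read as a masked Diels–Alder adduct. The C7–O/C8=C9 allylic acetate is the reduced, isomerised form of a cycloadduct between a 2-silyloxydiene (C5=C6–C7=C8) and the C9=C10 π bond of a trisubstituted allene, joined through the C1–C4 chain. One thermal intramolecular [4+2] closes rings A and B by forming C5–C10 and C8–C9. The allene axis dictates the quaternary C10 centre and, through trans fusion, C5. The surviving exocyclic C9=C11 alkene later moves into conjugation as C8=C9. The precursor is an acyclic, axially chiral allene–silyloxydiene that already carries the whole side chain.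

Key step: step 8

Remark: labdane numbering is used for all intermediates. The target SMILES is read as (5R,7R,10R,13E), i.e. the ent-labdane series with the C7 acetoxy group cis to the C10 methyl group. Compounds 1, 2, 5 and 7 are taken to be catalogue compounds.

Step 1
Reactants: 1 2,2-dimethylpent-4-enal; 2 diethyl (2-oxobutyl)phosphonate
Product: 3 (4E)-6,6-dimethylnona-4,8-dien-3-one
Conditions: NaH, THF, 0 °C → rt
Reagents that add atoms: none
Why: Horner–Wadsworth–Emmons olefination of the non-enolisable neopentyl aldehyde with the β-ketophosphonate anion should give the (E)-enone under thermodynamic control, which fixes the later C5=C6 diene geometry.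

Step 2
Reactants: 3 (4E)-6,6-dimethylnona-4,8-dien-3-one
Product: 4 tert-butyl{[(2Z,4E)-6,6-dimethylnona-2,4,8-trien-3-yl]oxy}dimethylsilane
Conditions: TBSOTf, Et3N, CH2Cl2, −78 → 0 °C
Reagents that add atoms: tert-butyldimethylsilyl trifluoromethanesulfonate, CC(C)(C)[Si](C)(C)OS(=O)(=O)C(F)(F)F
Why: Soft enolisation and O-silylation can only take place at the ethyl side because the γ-carbon is quaternary, and amine/silyl triflate conditions should give the (Z)-enol ether, which places the terminal methyl group on the outside of the diene.

Step 3
Reactants: 5 but-2-yn-1-ol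
Product: 6 but-2-ynal
Conditions: activated MnO2, CH2Cl2, rt; filtered and used as a dried solution
Reagents that add atoms: none
Why: Heterogeneous MnO2 oxidation of a propargylic alcohol should stop cleanly at the volatile ynal.

Step 4
Reactants: 7 methyl 3-methylbut-2-enoate
Product: 8 tert-butyl[(1-methoxy-3-methylbuta-1,3-dien-1-yl)oxy]dimethylsilane
Conditions: LDA, THF, −78 °C; TBSCl, DMPU, −78 °C → rt
Reagents that add atoms: tert-butyldimethylsilyl chloride, CC(C)(C)[Si](C)(C)Cl
Why: γ-Deprotonation of the senecioate gives the extended enolate, which is trapped on oxygen to give the silyl dienol ketene acetal.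

Step 5
Reactants: 6 but-2-ynal; 8 tert-butyl[(1-methoxy-3-methylbuta-1,3-dien-1-yl)oxy]dimethylsilane
Product: 9 methyl (2E,5S)-5-hydroxy-3-methyloct-2-en-6-ynoate
Conditions: SiCl4 (1.1 equiv), chiral bisphosphoramide (two N,N′-dimethyl-1,1′-binaphthyl-2,2′-diamine phosphoramide units joined by an N,N′-dimethylpentane-1,5-diamine linker, 5 mol %), i-Pr2NEt (cat.), CH2Cl2, −78 °C; aq. NaHCO3
Reagents that add atoms: none
Why: In this Lewis-base-activated vinylogous Mukaiyama aldol reaction the phosphoramide-bound silicon cation should activate the conjugated ynal in an open transition state, so that the s-trans dienolate attacks through its γ-carbon to give the (E)-enoate, and the catalyst antipode that shields the aldehyde face leading to the (5R)-carbinol is chosen so that the (5S)-alcohol forms.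

Step 6
Reactants: 9 methyl (2E,5S)-5-hydroxy-3-methyloct-2-en-6-ynoate
Product: 10 methyl (2E,5S)-5-[(diethoxyphosphoryl)oxy]-3-methyloct-2-en-6-ynoate
Conditions: ClP(O)(OEt)2, pyridine, DMAP (cat.), CH2Cl2, 0 °C → rt
Reagents that add atoms: diethyl chlorophosphate, CCOP(=O)(Cl)OCC
Why: O-Phosphorylation under mild base turns the propargylic alcohol into a leaving group without touching the C–O stereocentre.

Step 7
Reactants: 4 tert-butyl{[(2Z,4E)-6,6-dimethylnona-2,4,8-trien-3-yl]oxy}dimethylsilane; 10 methyl (2E,5S)-5-[(diethoxyphosphoryl)oxy]-3-methyloct-2-en-6-ynoate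
Product: 12 methyl (Ra,2E,12E,14Z)-14-[(tert-butyldimethylsilyl)oxy]-3,7,11,11-tetramethylhexadeca-2,5,6,12,14-pentaenoate, via alkylborane 11 (not isolated)
Conditions: 9-BBN-H dimer, THF, 0 °C → rt; then 10, CuOAc (10 mol %), t-BuOK (1 equiv per boron), THF, 40 °C
Reagents that add atoms: none
Why: 9-BBN-H should hydroborate only the terminal alkene, and the resulting alkylborate should undergo copper-catalysed γ-selective (anti-SN2′) alkyl–propargyl coupling at the methyl-bearing alkyne carbon, so that the (5S)-phosphate centre is transferred into the (Ra) allene axis (seen from the CH end with the C4 chain down, the C8 chain points right).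

Step 8
Reactants: 12 methyl (Ra,2E,12E,14Z)-14-[(tert-butyldimethylsilyl)oxy]-3,7,11,11-tetramethylhexadeca-2,5,6,12,14-pentaenoate
Product: 13 methyl (5R,8S,9(11)Z,10R,13E)-7-[(tert-butyldimethylsilyl)oxy]labda-6,9(11),13-trien-15-oate
Conditions: toluene (0.01 M), BHT, trace Et3N, sealed tube, 170 °C
Reagents that add atoms: none
Why: Heating should trigger a concerted, suprafacial [4+2] cycloaddition between the (E,Z)-2-silyloxydiene C5=C6–C7=C8 and the proximal allene π bond C9=C10, forming C5–C10 and C8–C9 (intramolecular Diels–Alder reaction; the closest known type is the thermal cycloaddition of diene-tethered allenes with axis-to-centre chirality transfer). Ring A closes through the C5–C10 bond as a six-membered ring across the C1–C4 tether (fused mode, chair-like tether held exo), and ring B is the cyclohexene created by the two new σ bonds. C10 is controlled by the allene axis, because the diene can reach only the C9=C10 face that carries the C11–H and not the face blocked by the C12 chain, so the (Ra)-allene gives (10R) and a (Z)-C9=C11 alkene. C5 follows from the E geometry of C5=C6 together with the tether-exo (angular methyl endo) transition state, which keeps C6 and C9 equatorial on the developing chair of ring A and gives the trans fusion; C8 is set by the Z-enol ether and is erased later. The step needs periselectivity for the proximal allene bond, which the tether length secures (six-membered ring A against a seven-membered alternative), and trans over cis fusion, which should be favoured because the tether-endo transition state must carry the silyloxydiene axially on ring A and fold C1–C2 under the diene. Both fusion isomers would share the allene-derived C10 configuration, so the enantiomeric purity should not depend on that preference.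

Step 9
Reactants: 13 methyl (5R,8S,9(11)Z,10R,13E)-7-[(tert-butyldimethylsilyl)oxy]labda-6,9(11),13-trien-15-oate
Product: 15 methyl (5R,10R,13E)-7-oxolabda-8,13-dien-15-oate, via deconjugated ketone 14 (not isolated)
Conditions: 2 M aq. HCl, THF, rt → 45 °C
Reagents that add atoms: none
Why: Acid hydrolysis of the silyl enol ether gives the β,γ-unsaturated ketone, and acid-catalysed enolisation toward C8 followed by γ-protonation at C11 should move the exocyclic alkene into the conjugated, tetrasubstituted C8=C9 position, which removes the C8 centre and leaves C5 and C10 untouched.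

Step 10
Reactants: 15 methyl (5R,10R,13E)-7-oxolabda-8,13-dien-15-oate
Product: 16 (5R,7R,10R,13E)-labda-8,13-diene-7,15-diol
Conditions: LiAlH4, Et2O, −40 → 0 °C; aq. NaOH work-up
Reagents that add atoms: none
Why: The hydride should reduce the enoate to the allylic alcohol and the enone in the 1,2 sense, attacking C7 axially from the face of the C5–H (anti to the axial C10 methyl) to give the pseudo-equatorial (7R) alcohol cis to C20, as in the reduction of 3-oxo-4-ene steroids.

Step 11
Reactants: 16 (5R,7R,10R,13E)-labda-8,13-diene-7,15-diol
Product: 17 (5R,7R,10R,13E)-labda-8,13-diene-7,15-diyl diacetate (target)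
Conditions: Ac2O, pyridine, DMAP (cat.), CH2Cl2, 0 °C → rt
Reagents that add atoms: acetic anhydride, CC(=O)OC(C)=O
Why: DMAP-catalysed acylation should esterify the primary and the secondary allylic hydroxyl groups without affecting any stereocentre.

**Compound list**

1 | 2,2-dimethylpent-4-enal | C=CCC(C)(C)C=O | starting material
2 | diethyl (2-oxobutyl)phosphonate | CCC(=O)CP(=O)(OCC)OCC | starting material
3 | (4E)-6,6-dimethylnona-4,8-dien-3-one | CCC(=O)/C=C/C(C)(C)CC=C | intermediate
4 | tert-butyl{[(2Z,4E)-6,6-dimethylnona-2,4,8-trien-3-yl]oxy}dimethylsilane | C/C=C(O[Si](C)(C)C(C)(C)C)/C=C/C(C)(C)CC=C | intermediate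
5 | but-2-yn-1-ol | CC#CCO | starting material
6 | but-2-ynal | CC#CC=O | intermediate
7 | methyl 3-methylbut-2-enoate | COC(=O)C=C(C)C | starting material
8 | tert-butyl[(1-methoxy-3-methylbuta-1,3-dien-1-yl)oxy]dimethylsilane | C=C(C)C=C(OC)O[Si](C)(C)C(C)(C)C | intermediate
9 | methyl (2E,5S)-5-hydroxy-3-methyloct-2-en-6-ynoate | CC#C[C@@H](O)C/C(C)=C/C(=O)OC | intermediate
10 | methyl (2E,5S)-5-[(diethoxyphosphoryl)oxy]-3-methyloct-2-en-6-ynoate | CC#C[C@@H](OP(=O)(OCC)OCC)C/C(C)=C/C(=O)OC | intermediate
11 | 9-{(5E,7Z)-7-[(tert-butyldimethylsilyl)oxy]-4,4-dimethylnona-5,7-dien-1-yl}-9-borabicyclo[3.3.1]nonane | C/C=C(O[Si](C)(C)C(C)(C)C)/C=C/C(C)(C)CCCB1C2CCCC1CCC2 | intermediate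
12 | methyl (Ra,2E,12E,14Z)-14-[(tert-butyldimethylsilyl)oxy]-3,7,11,11-tetramethylhexadeca-2,5,6,12,14-pentaenoate | COC(=O)/C=C(\C)CC([H])=[C@]=C(C)CCCC(C)(C)/C=C/C(O[Si](C)(C)C(C)(C)C)=C/C | intermediate
13 | methyl (5R,8S,9(11)Z,10R,13E)-7-[(tert-butyldimethylsilyl)oxy]labda-6,9(11),13-trien-15-oate | COC(=O)/C=C(\C)C/C=C1/[C@H](C)C(O[Si](C)(C)C(C)(C)C)=C[C@@H]2C(C)(C)CCC[C@@]12C | intermediate
14 | methyl (5R,8S,9(11)Z,10R,13E)-7-oxolabda-9(11),13-dien-15-oate | COC(=O)/C=C(\C)C/C=C1/[C@H](C)C(=O)C[C@@H]2C(C)(C)CCC[C@@]12C | intermediate
15 | methyl (5R,10R,13E)-7-oxolabda-8,13-dien-15-oate | COC(=O)/C=C(\C)CCC1=C(C)C(=O)C[C@@H]2C(C)(C)CCC[C@@]12C | intermediate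
16 | (5R,7R,10R,13E)-labda-8,13-diene-7,15-diol | OC/C=C(\C)CCC1=C(C)[C@H](O)C[C@@H]2C(C)(C)CCC[C@@]12C | intermediate
17 | (5R,7R,10R,13E)-labda-8,13-diene-7,15-diyl diacetate | CC(=O)OC/C=C(\C)CCC1=C(C)[C@H](OC(C)=O)C[C@@H]2C(C)(C)CCC[C@@]12C | target

**Step count.** Total: 11 steps. Longest linear sequence: 8 steps (steps 3, 5, 6, 7, 8, 9, 10 and 11, from but-2-yn-1-ol).

**Steps most likely to fail**

Step 8. The unactivated allene may react too slowly below the temperature at which the silyl dienol ether and the skipped polyene survive, and the preference for the tether-exo (trans-fused) transition state over the tether-endo one may be incomplete. The fallback sets out from 12 and comes back at 13. The pericyclic closure is replaced by a metal-templated formal [4+2]: zerovalent nickel (Ni(cod)2) or monovalent rhodium ([Rh(cod)Cl]2) with tris(2-biphenylyl) phosphite in THF at rt to 60 °C. Oxidative cyclisation of the diene with the proximal allene bond on the metal would give a metallacycle, which reductively eliminates to the same adduct 13, with the metal again binding the allene face anti to C12. This fallback makes no new compound (F0).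

Step 7. 9-BBN-H may not discriminate fully between the terminal alkene and the silyloxydiene of 4, and the acid- and alkoxide-labile dienol ether may be eroded during the coupling and its purification. The fallback sets out from 1 and comes back at 12; it moves allene formation ahead of diene construction. Aldehyde 1 is protected (HC(OMe)3, TsOH, MeOH) as 5,5-dimethoxy-4,4-dimethylpent-1-ene F1. F1 is hydroborated with 9-BBN-H and coupled with 10 under the same CuOAc/t-BuOK catalysis to give methyl (Ra,2E)-12,12-dimethoxy-3,7,11,11-tetramethyldodeca-2,5,6-trienoate F2. Mild acid (PPTS, wet acetone) releases methyl (Ra,2E)-3,7,11,11-tetramethyl-12-oxododeca-2,5,6-trienoate F3. Horner–Wadsworth–Emmons reaction of F3 with 2 (NaH, THF) gives methyl (Ra,2E,12E)-3,7,11,11-tetramethyl-14-oxohexadeca-2,5,6,12-tetraenoate F4, and silylation of F4 (TBSOTf, Et3N) gives 12.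

Step 5. With the small ynal the addition may show poor γ-selectivity or facial selectivity, or may proceed through the s-cis dienolate to the (Z)-enoate, which lactonises. The fallback sets out from 6 and comes back at 9; it separates the carbinol-forming and alkene-forming events. Asymmetric propargylation of 6 with allenylboronic acid pinacol ester under a chiral 3,3′-bis(2,4,6-triisopropylphenyl)-BINOL hydrogen phosphate (antipode chosen for the S-carbinol) gives (4S)-hepta-1,5-diyn-4-ol F5. Zirconium-catalysed syn methylalumination of the terminal alkyne of F5 (Me3Al, Cp2ZrCl2, CH2Cl2), followed by quenching the alkenylalane with methyl chloroformate, gives 9 with the E geometry fixed by the carbometalation.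

**Further compounds**

F0 | step 8 | none | none
F1 | step 7 | 5,5-dimethoxy-4,4-dimethylpent-1-ene | C=CCC(C)(C)C(OC)OC
F2 | step 7 | methyl (Ra,2E)-12,12-dimethoxy-3,7,11,11-tetramethyldodeca-2,5,6-trienoate | COC(=O)/C=C(\C)CC([H])=[C@]=C(C)CCCC(C)(C)C(OC)OC
F3 | step 7 | methyl (Ra,2E)-3,7,11,11-tetramethyl-12-oxododeca-2,5,6-trienoate | COC(=O)/C=C(\C)CC([H])=[C@]=C(C)CCCC(C)(C)C=O
F4 | step 7 | methyl (Ra,2E,12E)-3,7,11,11-tetramethyl-14-oxohexadeca-2,5,6,12-tetraenoate | COC(=O)/C=C(\C)CC([H])=[C@]=C(C)CCCC(C)(C)/C=C/C(=O)CC
F5 | step 5 | (4S)-hepta-1,5-diyn-4-ol | CC#C[C@@H](O)CC#C
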